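**Strategy.** The route rests on cutting the C15–C16 bond of the bicyclo[2.2.2]octane. The key step exploits the fact that the C15 carbonyl sits on quaternary C8 while C16 hangs on the C12 bridgehead of ring C. A samarium ketyl generated from a C8 formyl group adds to a 12(16)-exocyclic methylene, closing ring C8–C15–C16–C12–C13–C14 and creating the C12 bridgehead centre in one operation, with no stereochemical choice. The precursor is a tricyclic δ-lactone (lactone, ring B, ring C) carrying the C14 acetate. Its ring C comes from an aldol, hydroxymethylation and intramolecular allylsilane addition on a cyclohexanone made by asymmetric conjugate addition.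

Key step: step 10

Remark on the chemistry: locants follow the atisane skeleton mapped onto the target (C3 lactone carbonyl, C5 isopropenyl-bearing CH, C8 and C12 bridgeheads, C9 lactone O-bearing carbon, C10 methyl-bearing carbon, C14 acetoxy carbon, C15 ketone, C16=C17 methylene); the target is taken as 5S,8S,9S,10S,12R,14S, as derived from the given structure.

**Step 1**
Reactants: 1 2-methylcyclohex-2-en-1-one; 2 isopropenylmagnesium bromide
Product: 3 (3R)-2-methyl-3-(prop-1-en-2-yl)cyclohexan-1-one (C2 epimers)
Conditions: 2 (1.2 equiv), Cu(OTf)2 (3 mol %), chiral imidazolinium-derived NHC ligand (4 mol %), Et2O, −30 °C; aq. NH4Cl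
Reagents that add atoms: none
Why: Copper-catalysed asymmetric conjugate addition of a Grignard reagent to an α-substituted cyclic enone, in which the chiral NHC–copper complex selects the enone face and so sets C5 (the C2 centre is re-enolised in step 2 and need not be controlled).

**Step 2**
Reactants: 3 (3R)-2-methyl-3-(prop-1-en-2-yl)cyclohexan-1-one; 4 methyl acrylate
Product: 5 methyl 3-[(1S,6S)-1-methyl-2-oxo-6-(prop-1-en-2-yl)cyclohexyl]propanoate
Conditions: 4 (1.5 equiv), KOtBu (0.1 equiv), t-BuOH–THF, 0 °C → rt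
Reagents that add atoms: none
Why: Thermodynamic Michael addition through the more substituted (C10) potassium enolate, with the acrylate approaching anti to the adjacent C5 isopropenyl group, so that the C10 methyl ends up cis to the isopropenyl group.

**Step 3**
Reactants: 6 3-methylbut-3-en-1-ol
Product: 8 3-[(trimethylsilyl)methyl]but-3-en-1-ol, via bis-silyl ether 7 (not isolated)
Conditions: n-BuLi (2.2 equiv), TMEDA, Et2O–hexane, 0 °C → rt; Me3SiCl (2.3 equiv), −78 °C → rt; K2CO3, MeOH, rt
Reagents that add atoms: chlorotrimethylsilane C[Si](C)(C)Cl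
Why: Alkoxide-directed allylic lithiation of the methyl group gives a dianion that is silylated on carbon and oxygen, and methanolysis then removes only the O-silyl group.

**Step 4**
Reactants: 8 3-[(trimethylsilyl)methyl]but-3-en-1-ol
Product: 9 3-[(trimethylsilyl)methyl]but-3-enal
Conditions: Dess–Martin periodinane, NaHCO3, CH2Cl2, 0 °C; used crude
Reagents that add atoms: none
Why: Buffered Dess–Martin oxidation should give the β,γ-unsaturated aldehyde without migration of the double bond into conjugation.

**Step 5**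
Reactants: 5 methyl 3-[(1S,6S)-1-methyl-2-oxo-6-(prop-1-en-2-yl)cyclohexyl]propanoate; 9 3-[(trimethylsilyl)methyl]but-3-enal
Product: 12 methyl 3-[(1S,3S,6S)-3-[(1S)-1-hydroxy-3-(trimethylsilylmethyl)but-3-enyl]-1-methyl-2-oxo-6-(prop-1-en-2-yl)cyclohexyl]propanoate, via boron enolate 10 (not isolated), via boron aldolate 11 (not isolated)
Conditions: c-Hex2BCl, Et3N, Et2O, −78 → 0 °C; 9, −78 °C; MeOH, pH 7 buffer, H2O2, 0 °C
Reagents that add atoms: none
Why: Boron aldol reaction in which only C8 can be enolised, the ring-constrained (E)-enolate reacts through a Zimmerman–Traxler chair (anti aldol) on the face anti to the pseudoaxial C10 methyl, and these two elements together set C14 as S.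

**Step 6**
Reactants: 12 aldol adduct
Product: 15 methyl 3-[(1S,3S,6S)-3-[(1S)-1-hydroxy-3-(trimethylsilylmethyl)but-3-enyl]-3-(hydroxymethyl)-1-methyl-2-oxo-6-(prop-1-en-2-yl)cyclohexyl]propanoate, via bis-silyl enol ether 13 (not isolated), via silyl ether 14 (not isolated)
Conditions: Me3SiOTf (2.5 equiv), Et3N (4 equiv), CH2Cl2, 0 °C → rt; solvent switch; 37% aq. HCHO, Sc(OTf)3 (10 mol %), THF, rt; citric acid, MeOH, rt
Reagents that add atoms: formaldehyde C=O
Why: Soft enolisation can only go towards C8 and gives the tetrasubstituted silyl enol ether, whose Sc(OTf)3-catalysed Mukaiyama aldol reaction with aqueous formaldehyde (hydroxymethylation) should occur on the face anti to the pseudoaxial C10 methyl, placing C15 trans to that methyl and the C14 chain cis to it (C8 quaternary centre).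

**Step 7**
Reactants: 15 diol ketone
Product: 17 (5S,8S,9S,10S,14S)-14,15-dihydroxy-17-nor-3,4:15,16-diseco-atisa-4(18),12(16)-dien-3,9-olide, via hydroxy ester 16 (not isolated)
Conditions: EtAlCl2 (3.5 equiv), CH2Cl2, −78 → −20 °C; aq. Rochelle salt; PPTS (cat.), toluene, 60 °C
Reagents that add atoms: none
Why: Intramolecular Hosomi–Sakurai allylation of the aluminium-chelated C9 ketone closes ring C; because the allylsilane chain sits on C8 syn to the C10 methyl, the C9–C11 bond can only form on that face (cis fusion), which puts O9 anti to the methyl and cis to the C1 ester chain so that the tertiary alcohol lactonises.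

**Step 8**
Reactants: 17 lactone diol
Product: 18 (5S,8S,9S,10S,14S)-14-hydroxy-15-oxo-17-nor-3,4:15,16-diseco-atisa-4(18),12(16)-dien-3,9-olide
Conditions: TEMPO (0.2 equiv), PhI(OAc)2 (1.3 equiv), CH2Cl2, rt
Reagents that add atoms: none
Why: TEMPO/PhI(OAc)2 oxidation is selective for the primary C15 alcohol over the hindered secondary C14 alcohol.

**Step 9**
Reactants: 18 hydroxy aldehyde
Product: 19 (5S,8S,9S,10S,14S)-14-acetoxy-15-oxo-17-nor-3,4:15,16-diseco-atisa-4(18),12(16)-dien-3,9-olide
Conditions: Ac2O, pyridine, DMAP (cat.), CH2Cl2, 0 °C → rt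
Reagents that add atoms: acetic anhydride CC(=O)OC(C)=O
Why: DMAP-catalysed acetylation of the only free hydroxyl, the aldehyde having no α-hydrogen so that neither enolisation nor β-elimination can interfere.

**Step 10**
Reactants: 19 acetoxy aldehyde
Product: 20 (5S,8S,9S,10S,12R,14S)-14-acetoxy-15-hydroxy-17-nor-3,4-seco-atis-4(18)-en-3,9-olide (C15 epimers)
Conditions: SmI2 (3 equiv), HMPA (12 equiv), t-BuOH (2 equiv), THF (5 mM), −40 → 0 °C; aq. NH4Cl at low temperature
Reagents that add atoms: none
Why: Divalent samarium reduces the C15 aldehyde (lactone and acetate are inert) to a ketyl radical anion that adds to the CH2 terminus (C16) of the 12(16)-alkene, and the tertiary C12 radical is then reduced and protonated by t-BuOH. The closest known reaction type is the SmI2–HMPA ketyl–olefin cyclisation of aldehydes onto unactivated 1,1-disubstituted alkenes. Ring C8–C15–C16–C12–C13–C14 closes in the 6-endo-trig mode, favoured because attack at the terminal carbon gives a tertiary radical whereas the 5-exo alternative would give a primary radical on a strained bicyclo[2.2.1]heptane. C12 is the only new stereocentre that is kept: the C15–C16 bond can only form on the face of ring C that carries the axial C15 group on C8, so its configuration follows from C8 and the hydrogen enters from outside the cage, while the C15 carbinol configuration is immaterial because step 11 oxidises it. The step needs selectivity for the ring C alkene over the isopropenyl group, secured by distance (the isopropenyl group is equatorial on ring B and cannot reach C15), and cyclisation faster than simple reduction, for which high dilution and a single weak proton source are used.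

**Step 11**
Reactants: 20 tetracyclic alcohol
Product: 21 (5S,8S,9S,10S,12R,14S)-14-acetoxy-15-oxo-17-nor-3,4-seco-atis-4(18)-en-3,9-olide
Conditions: Dess–Martin periodinane, NaHCO3, CH2Cl2, rt
Reagents that add atoms: none
Why: Dess–Martin oxidation of the only free alcohol, the β-acetoxy and β-acyloxy groups being unable to eliminate because C8 bears no hydrogen.

**Step 12**
Reactants: 21 tetracyclic ketone
Product: 22 crotobarin, (5S,8S,9S,10S,12R,14S)-14-acetoxy-15-oxo-3,4-seco-atisa-4(18),16-dien-3,9-olide
Conditions: (CH2O)n, PhNHMe·CF3CO2H, THF, reflux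
Reagents that add atoms: formaldehyde (as paraformaldehyde) C=O
Why: Acid-mediated Mannich condensation with formaldehyde followed by amine elimination (α-methylenation), C16 being the only enolisable position of the C15 ketone.

**Compound list**
1 | 2-methylcyclohex-2-en-1-one | CC1=CCCCC1=O | starting material
2 | isopropenylmagnesium bromide (prop-1-en-2-ylmagnesium bromide) | CC(=C)[Mg]Br | starting material
3 | (3R)-2-methyl-3-(prop-1-en-2-yl)cyclohexan-1-one, C2 epimers | CC1C(=O)CCC[C@H]1C(C)=C | intermediate
4 | methyl acrylate | C=CC(=O)OC | starting material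
5 | methyl 3-[(1S,6S)-1-methyl-2-oxo-6-(prop-1-en-2-yl)cyclohexyl]propanoate (C10 methyl cis to C5 isopropenyl) | COC(=O)CC[C@]1(C)C(=O)CCC[C@H]1C(C)=C | intermediate
6 | 3-methylbut-3-en-1-ol | CC(=C)CCO | starting material
7 | trimethyl{[3-(trimethylsilylmethyl)but-3-en-1-yl]oxy}silane | C[Si](C)(C)CC(=C)CCO[Si](C)(C)C | intermediate
8 | 3-[(trimethylsilyl)methyl]but-3-en-1-ol | C[Si](C)(C)CC(=C)CCO | intermediate
9 | 3-[(trimethylsilyl)methyl]but-3-enal | C[Si](C)(C)CC(=C)CC=O | intermediate
10 | dicyclohexylboron enolate of 5 (C8=C9, O9–B) | C1=C(OB(C2CCCCC2)C2CCCCC2)[C@@](C)(CCC(=O)OC)[C@H](C(=C)C)CC1 | intermediate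
11 | dicyclohexylboron aldolate of 12 (O14–B) | C[Si](C)(C)CC(=C)C[C@H](OB(C2CCCCC2)C2CCCCC2)[C@@H]1CC[C@@H](C(=C)C)[C@](C)(CCC(=O)OC)C1=O | intermediate
12 | methyl 3-[(1S,3S,6S)-3-[(1S)-1-hydroxy-3-(trimethylsilylmethyl)but-3-enyl]-1-methyl-2-oxo-6-(prop-1-en-2-yl)cyclohexyl]propanoate (anti aldol, 14S) | C[Si](C)(C)CC(=C)C[C@H](O)[C@@H]1CC[C@@H](C(=C)C)[C@](C)(CCC(=O)OC)C1=O | intermediate
13 | C9 trimethylsilyl enol ether (C8=C9) and C14 trimethylsilyl ether of 12 | C[Si](C)(C)CC(=C)C[C@H](O[Si](C)(C)C)C1=C(O[Si](C)(C)C)[C@@](C)(CCC(=O)OC)[C@H](C(=C)C)CC1 | intermediate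
14 | C14 O-trimethylsilyl ether of 15 | OC[C@@]1(CC[C@@H](C(=C)C)[C@](C)(CCC(=O)OC)C1=O)[C@@H](O[Si](C)(C)C)CC(=C)C[Si](C)(C)C | intermediate
15 | methyl 3-[(1S,3S,6S)-3-[(1S)-1-hydroxy-3-(trimethylsilylmethyl)but-3-enyl]-3-(hydroxymethyl)-1-methyl-2-oxo-6-(prop-1-en-2-yl)cyclohexyl]propanoate (C15 trans, C14 chain cis to the C10 methyl) | OC[C@@]1(CC[C@@H](C(=C)C)[C@](C)(CCC(=O)OC)C1=O)[C@@H](O)CC(=C)C[Si](C)(C)C | intermediate
16 | ring C-closed triol methyl ester (9-OH, 14-OH, 15-OH, 12(16)-methylene; configuration as in 17) | OC[C@]12CC[C@@H](C(=C)C)[C@](C)(CCC(=O)OC)[C@@]1(O)CC(=C)C[C@@H]2O | intermediate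
17 | (5S,8S,9S,10S,14S)-14,15-dihydroxy-17-nor-3,4:15,16-diseco-atisa-4(18),12(16)-dien-3,9-olide | OC[C@]12CC[C@@H](C(=C)C)[C@]3(C)CCC(=O)O[C@@]31CC(=C)C[C@@H]2O | intermediate
18 | (5S,8S,9S,10S,14S)-14-hydroxy-15-oxo-17-nor-3,4:15,16-diseco-atisa-4(18),12(16)-dien-3,9-olide | O=C[C@]12CC[C@@H](C(=C)C)[C@]3(C)CCC(=O)O[C@@]31CC(=C)C[C@@H]2O | intermediate
19 | (5S,8S,9S,10S,14S)-14-acetoxy-15-oxo-17-nor-3,4:15,16-diseco-atisa-4(18),12(16)-dien-3,9-olide | O=C[C@]12CC[C@@H](C(=C)C)[C@]3(C)CCC(=O)O[C@@]31CC(=C)C[C@@H]2OC(C)=O | intermediate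
20 | (5S,8S,9S,10S,12R,14S)-14-acetoxy-15-hydroxy-17-nor-3,4-seco-atis-4(18)-en-3,9-olide, C15 epimers | C1C(O)[C@]23CC[C@@H](C(=C)C)[C@]4(C)CCC(=O)O[C@@]42C[C@H]1C[C@@H]3OC(C)=O | intermediate
21 | (5S,8S,9S,10S,12R,14S)-14-acetoxy-15-oxo-17-nor-3,4-seco-atis-4(18)-en-3,9-olide | C1C(=O)[C@]23CC[C@@H](C(=C)C)[C@]4(C)CCC(=O)O[C@@]42C[C@H]1C[C@@H]3OC(C)=O | intermediate
22 | crotobarin | C=C1C(=O)[C@]23CC[C@@H](C(=C)C)[C@]4(C)CCC(=O)O[C@@]42C[C@H]1C[C@@H]3OC(C)=O | target

**Total step count:** 12. **Longest linear sequence:** 10 steps (steps 1, 2, 5–12); steps 3 and 4 form the side branch.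

**Steps most likely to fail**

Step 10 (key step). The ketyl may be reduced to the primary alcohol or dimerise before it attacks the unactivated alkene in the endo mode, and the acetyl group may migrate from O14 to the new samarium alkoxide at O15. The fallback sets out from 19 and closes the same C15–C16 bond by a polar route. TiCl4 (1.1 equiv), CH2Cl2, −78 °C should trigger a Prins-type cation–olefin cyclisation in which the C12 bridgehead cation is captured by chloride, giving (5S,8S,9S,10S,14S)-14-acetoxy-12-chloro-15-hydroxy-17-nor-3,4-seco-atis-4(18)-en-3,9-olide F1. Bu3SnH, AIBN, toluene, 80 °C then removes the bridgehead chlorine, and the sequence comes back to the route at 20.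

Step 7. The allylsilane may fail to add to a ketone flanked by two quaternary carbons, with protodesilylation or Lewis acid-induced retro-aldol loss of formaldehyde taking over. The fallback sets out from 15. 2,2-Dimethoxypropane and PPTS protect the 1,3-diol as the acetonide of 15 F2. NBS, propylene oxide, CH2Cl2, −78 °C converts the allylsilane into the allylic bromide acetonide F3. SmI2, HMPA, THF then performs an intramolecular Barbier addition to C9 (organosamarium additions tolerate hindered ketones), and the alkoxide lactonises to the acetonide of 17 F4. Aqueous AcOH at 40 °C removes the acetonide, and the sequence comes back at 17.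

Step 6. Formation of the tetrasubstituted silyl enol ether may be slow, the C14 silyloxy group may be lost by elimination to the enone, and facial selectivity at C8 may be poor. The fallback sets out from 5 and replaces steps 5 and 6 by chelation-controlled lithium chemistry on the carboxylate, whose α-hydrogens do not compete. LiOH, THF–H2O gives 3-[(1S,6S)-1-methyl-2-oxo-6-(prop-1-en-2-yl)cyclohexyl]propanoic acid F5. LDA (2.1 equiv), THF, −78 °C, then 9, gives the anti aldol acid F6. LDA (3.2 equiv), THF–DMPU, −78 → −40 °C, then gaseous formaldehyde, should hydroxymethylate the chelated lithium aldolate–enolate on the face anti to both the C13 chain and the C10 methyl, giving the diol acid F7. Me3SiCHN2, MeOH–toluene re-forms the methyl ester, and the sequence comes back at 15.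

**Further compounds**
F1 | step 10 | (5S,8S,9S,10S,14S)-14-acetoxy-12-chloro-15-hydroxy-17-nor-3,4-seco-atis-4(18)-en-3,9-olide | C1C(O)[C@]23CC[C@@H](C(=C)C)[C@]4(C)CCC(=O)O[C@@]42C[C@@]1(Cl)C[C@@H]3OC(C)=O
F2 | step 7 | acetonide (O14, O15) of 15 | CC1(C)OC[C@@]2(CC[C@@H](C(=C)C)[C@](C)(CCC(=O)OC)C2=O)[C@H](CC(=C)C[Si](C)(C)C)O1
F3 | step 7 | allylic bromide acetonide (CH2Br in place of CH2SiMe3 of F2) | CC1(C)OC[C@@]2(CC[C@@H](C(=C)C)[C@](C)(CCC(=O)OC)C2=O)[C@H](CC(=C)CBr)O1
F4 | step 7 | acetonide (O14, O15) of 17 | CC4(C)OC[C@]12CC[C@@H](C(=C)C)[C@]3(C)CCC(=O)O[C@@]31CC(=C)C[C@@H]2O4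
F5 | step 6 | 3-[(1S,6S)-1-methyl-2-oxo-6-(prop-1-en-2-yl)cyclohexyl]propanoic acid | OC(=O)CC[C@]1(C)C(=O)CCC[C@H]1C(C)=C
F6 | step 6 | carboxylic acid corresponding to 12 | C[Si](C)(C)CC(=C)C[C@H](O)[C@@H]1CC[C@@H](C(=C)C)[C@](C)(CCC(=O)O)C1=O
F7 | step 6 | carboxylic acid corresponding to 15 | OC[C@@]1(CC[C@@H](C(=C)C)[C@](C)(CCC(=O)O)C1=O)[C@@H](O)CC(=C)C[Si](C)(C)C
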